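**Plan**

- Ring locants: C1 (CHOAc), C2 (CMe), C3 (=CH), C4 (C=O), C5 (oxirane carbon bearing the chain), C6 (oxirane CH). The retrosynthesis cuts, in order: the C1–OAc bond (with inversion); the C2–CH3 bond, with the carbonyl moved from C4 back to C2; the C6–O bond of the oxirane (reopened to a C1–C6 oxirane and a C5 hydroxyl); the C1/C6 oxygen; the C5–O bond (back to a phenol); and the aryl–C1' bond to the chain.
- Forward: farnesol is oxidized at C12' and converted into a silyloxy farnesyl bromide, which is joined to a 4-silyloxyphenylcopper. Dearomatization then turns the arene into the carbocycle, a first oxirane is placed on C1–C6, and the epoxide migration builds the C5–C6 oxirane of the target. Methyl addition, carbonyl transposition, inversion/acetylation at C1 and desilylation finish the route.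
- Enabling feature: C5 carries both the chain and an oxygen. With the carbonyl at C2 and the methyl absent, C5 is the carbinol carbon of a 4-alkyl-4-hydroxycyclohexa-2,5-dienone whose arms C3=C4 and C1=C6 are enantiotopic. An oxirane on C1–C6 anti to the C5 oxygen can then pass C6 over to that oxygen.
- Stereochemistry: a cinchona phase-transfer epoxidation selects the C1=C6 arm on the face anti to the C5 silyloxy group, which fixes C5. The migration inverts C6 under control of C5, a Mitsunobu reaction inverts C1, and the three E alkenes come from farnesol.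

Key step: step 13

Conventions: "silyloxyfarnesyl" means (2E,6E,10E)-12-(tert-butyldiphenylsilyloxy)-3,7,11-trimethyldodeca-2,6,10-trien-1-yl. Ring locants C1–C6 are those of the plan and are kept for every ring compound.

Of the pseudo-enantiomeric N-benzylcinchoninium and N-benzylcinchonidinium chlorides, the one that directs the peroxide to the C1=C6 arm of dienone 14 is used in step 11.

**Route**

Step 1
Reactants: 1 (2E,6E)-farnesol
Product: 2 (2E,6E)-farnesyl acetate
Conditions: Ac2O, pyridine, DMAP (cat.), CH2Cl2, 0 °C → rt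
Reagents that add atoms: acetic anhydride, CC(=O)OC(C)=O
Why: DMAP-catalysed acylation of the primary allylic alcohol masks C1' so that the next oxidation is directed only to the far end of the chain.

Step 2
Reactants: 2 (2E,6E)-farnesyl acetate
Product: 3 (2E,6E,10E)-12-hydroxyfarnesyl acetate
Conditions: SeO2 (cat.), t-BuOOH, salicylic acid (cat.), CH2Cl2, 0 °C → rt
Reagents that add atoms: tert-butyl hydroperoxide, CC(C)(C)OO (oxygen atom, passed on through catalytic SeO2)
Why: The Riley allylic oxidation (ene reaction then [2,3] shift) is fastest at the electron-rich terminal trisubstituted alkene and selective for its E methyl group, so the (10E)-12-alcohol should dominate if the reaction is stopped before over-oxidation to the enal.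

Step 3
Reactants: 3 (2E,6E,10E)-12-hydroxyfarnesyl acetate
Product: 4 (2E,6E,10E)-12-(tert-butyldiphenylsilyloxy)farnesyl acetate
Conditions: t-BuPh2SiCl, imidazole, DMF, rt
Reagents that add atoms: tert-butyldiphenylsilyl chloride, CC(C)(C)[Si](Cl)(c1ccccc1)c1ccccc1
Why: Silylation of the primary alcohol installs a robust ether that should outlast the two later removals of triethylsilyl groups.

Step 4
Reactants: 4 (2E,6E,10E)-12-(tert-butyldiphenylsilyloxy)farnesyl acetate
Product: 5 (2E,6E,10E)-12-(tert-butyldiphenylsilyloxy)farnesol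
Conditions: K2CO3 (cat.), MeOH, rt
Reagents that add atoms: none
Why: Base-catalysed transesterification removes the acetate and leaves the silyl ether and the alkenes untouched.

Step 5
Reactants: 5 (2E,6E,10E)-12-(tert-butyldiphenylsilyloxy)farnesol
Product: 6 (2E,6E,10E)-12-(tert-butyldiphenylsilyloxy)farnesyl bromide
Conditions: PBr3, pyridine (cat.), Et2O, −10 °C
Reagents that add atoms: phosphorus tribromide, BrP(Br)Br
Why: Bromination of the primary allylic alcohol through its phosphite ester proceeds by SN2 displacement and should keep the 2E geometry, as it does for farnesyl bromide itself.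

Step 6
Reactants: 7 4-bromophenol
Product: 8 (4-bromophenoxy)-tert-butyldimethylsilane
Conditions: t-BuMe2SiCl, imidazole, DMF, rt
Reagents that add atoms: tert-butyldimethylsilyl chloride, CC(C)(C)[Si](C)(C)Cl
Why: Silylation of the phenol removes the acidic proton so that the aryl bromide can be metalated.

Step 7
Reactants: 8 (4-bromophenoxy)-tert-butyldimethylsilane; 6 (2E,6E,10E)-12-(tert-butyldiphenylsilyloxy)farnesyl bromide
Product: 11 tert-butyldimethylsilyl 4-(silyloxyfarnesyl)phenyl ether, via aryllithium 9 (not isolated), via arylcopper 10 (not isolated)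
Conditions: n-BuLi, THF, −78 °C; CuBr·SMe2, −78 → −40 °C; then 6, −78 → 0 °C
Reagents that add atoms: none
Why: Bromine–lithium exchange and transmetalation give an arylcopper that should substitute the primary allylic bromide at C1' (SN2 rather than SN2', since the γ-carbon is fully substituted) in a copper-mediated allylic cross-coupling that keeps the E alkene.

Step 8
Reactants: 11 tert-butyldimethylsilyl 4-(silyloxyfarnesyl)phenyl ether
Product: 12 4-(silyloxyfarnesyl)phenol
Conditions: Cs2CO3 (0.5 equiv), DMF–H2O, rt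
Reagents that add atoms: none
Why: Carbonate-mediated hydrolysis cleaves aryl silyl ethers selectively because phenoxide is the better leaving group, so the alkyl tert-butyldiphenylsilyl ether should remain.

Step 9
Reactants: 12 4-(silyloxyfarnesyl)phenol
Product: 13 4-hydroxy-4-(silyloxyfarnesyl)cyclohexa-2,5-dienone
Conditions: PhI(OAc)2, MeCN–H2O, 0 °C
Reagents that add atoms: water, O
Why: Oxidative dearomatization of a para-alkylphenol by the trivalent iodine reagent lets water attack the para carbon, which gives the achiral para-quinol; the isolated alkenes should not react with the unactivated reagent.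

Step 10
Reactants: 13 4-hydroxy-4-(silyloxyfarnesyl)cyclohexa-2,5-dienone
Product: 14 4-(triethylsilyloxy)-4-(silyloxyfarnesyl)cyclohexa-2,5-dienone
Conditions: Et3SiOTf, 2,6-lutidine, CH2Cl2, −78 °C
Reagents that add atoms: triethylsilyl trifluoromethanesulfonate, CC[Si](CC)(CC)OS(=O)(=O)C(F)(F)F
Why: Silyl triflate silylation of the tertiary alcohol removes the hydrogen-bond donor that would steer a peroxide to the syn face and places a bulky group on that face instead.

Step 11
Reactants: 14 4-(triethylsilyloxy)-4-(silyloxyfarnesyl)cyclohexa-2,5-dienone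
Product: 15 (1R,5S,6S)-1,6-epoxy-5-(triethylsilyloxy)-5-(silyloxyfarnesyl)cyclohex-3-en-2-one (oxirane anti to the C5 silyloxy group)
Conditions: t-BuOOH (1.1 equiv), aq. NaOH, N-benzylcinchoninium or N-benzylcinchonidinium chloride (cat., the pseudo-enantiomer that delivers 15), toluene, 0 °C
Reagents that add atoms: tert-butyl hydroperoxide, CC(C)(C)OO
Why: Asymmetric Weitz–Scheffer epoxidation under chiral phase-transfer catalysis desymmetrizes the dienone: the ion-paired peroxide should select the C1=C6 arm (setting C5), and the bulky C5 silyloxy group together with the preference for attack anti to the C–O bond should direct it to the opposite face (setting C1 and C6).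

Step 12
Reactants: 15 (1R,5S,6S)-1,6-epoxy-5-(triethylsilyloxy)-5-(silyloxyfarnesyl)cyclohex-3-en-2-one
Product: 16 (1R,5S,6S)-1,6-epoxy-5-hydroxy-5-(silyloxyfarnesyl)cyclohex-3-en-2-one (oxirane anti to the C5 hydroxyl)
Conditions: HF·pyridine, pyridine, THF, 0 °C
Reagents that add atoms: none
Why: Buffered HF cleaves the triethylsilyl ether much faster than the tert-butyldiphenylsilyl ether, and the α,β-epoxy ketone is deactivated towards acid opening.

Step 13
Reactants: 16 (1R,5S,6S)-1,6-epoxy-5-hydroxy-5-(silyloxyfarnesyl)cyclohex-3-en-2-one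
Product: 19 (1R,5S,6R)-5,6-epoxy-1-hydroxy-5-(silyloxyfarnesyl)cyclohex-3-en-2-one, via tertiary sodium alkoxide 17 (not isolated), via rearranged sodium alkoxide 18 (not isolated)
Conditions: NaN(SiMe3)2 (1.0 equiv), THF, −78 → −20 °C; AcOH (1.0 equiv), −78 °C
Reagents that add atoms: none
Why: NaN(SiMe3)2 removes the C5 hydroxyl proton, and the tertiary alkoxide 17, which lies anti-periplanar to the C6–O bond of the C1–C6 oxirane, displaces that oxygen from C6 in an intramolecular SN2 reaction to give the α-keto alkoxide 18, which acetic acid protonates to 19; this is a Payne rearrangement (epoxide migration) of a trans-2,3-epoxy alcohol. The new C5–C6 oxirane closes in the 3-exo-tet mode, whereas attack at C1 would need a four-membered 4-endo closure and is not expected. C6 is inverted from S to R under control of the C5 carbinol centre, because the oxygen can only enter from the face that carries it; C1 and C5 are untouched, so the C1 hydroxyl ends anti to the new oxirane. The step needs the equilibrium to lie on the product side, which the trisubstituted oxirane and the less basic secondary α-keto alkoxide should secure. It also needs migration to outrun fragmentation of the alkoxide and enolization of the product, which one equivalent of base, the sodium counter-ion, the low temperature and the C1 alkoxide (it disfavours removal of the C1 proton) are meant to ensure.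

Step 14
Reactants: 19 (1R,5S,6R)-5,6-epoxy-1-hydroxy-5-(silyloxyfarnesyl)cyclohex-3-en-2-one
Product: 20 (1R,5S,6R)-5,6-epoxy-1-(triethylsilyloxy)-5-(silyloxyfarnesyl)cyclohex-3-en-2-one
Conditions: Et3SiCl, imidazole, CH2Cl2, 0 °C
Reagents that add atoms: chlorotriethylsilane, CC[Si](Cl)(CC)CC
Why: Silylation of the secondary α-ketol hydroxyl under weakly basic conditions removes the acidic proton before the organometallic step and can later be undone without touching the chain ether.

Step 15
Reactants: 20 (1R,5S,6R)-5,6-epoxy-1-(triethylsilyloxy)-5-(silyloxyfarnesyl)cyclohex-3-en-2-one; 21 methyllithium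
Product: 23 (1R,5S,6R)-5,6-epoxy-2-methyl-1-(triethylsilyloxy)-5-(silyloxyfarnesyl)cyclohex-3-en-2-ol as a mixture of C2 epimers, via methylcerium dichloride 22 (not isolated)
Conditions: CeCl3 (anhydrous), MeLi, THF, −78 °C; then 20, −78 °C; pH 7 buffer
Reagents that add atoms: methyllithium, [Li]C
Why: The weakly basic organocerium reagent adds 1,2 to the enone carbonyl without removing the C1 proton or opening the vinyl oxirane; attack anti to the C1 silyloxy group should dominate, and the C2 configuration is of no consequence because C2 becomes sp2 in the next step.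

Step 16
Reactants: 23 (1R,5S,6R)-5,6-epoxy-2-methyl-1-(triethylsilyloxy)-5-(silyloxyfarnesyl)cyclohex-3-en-2-ol
Product: 24 (1S,5R,6R)-5,6-epoxy-2-methyl-1-(triethylsilyloxy)-5-(silyloxyfarnesyl)cyclohex-2-en-4-one
Conditions: (C5H5NH)2Cr2O7, 4 Å MS, CH2Cl2, rt
Reagents that add atoms: pyridinium dichromate, [O-][Cr](=O)(=O)O[Cr](=O)(=O)[O-].c1cc[nH+]cc1.c1cc[nH+]cc1 (supplies the C4 carbonyl oxygen)
Why: In the Babler–Dauben oxidative transposition the chromate ester of the tertiary allylic alcohol undergoes a [3,3] shift to C4 and is then oxidized, which delivers the methyl-substituted C2=C3 alkene and the C4 ketone together; the nearly neutral dichromate is chosen to spare the allylic oxirane.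

Step 17
Reactants: 24 (1S,5R,6R)-5,6-epoxy-2-methyl-1-(triethylsilyloxy)-5-(silyloxyfarnesyl)cyclohex-2-en-4-one
Product: 25 (1S,5R,6R)-5,6-epoxy-1-hydroxy-2-methyl-5-(silyloxyfarnesyl)cyclohex-2-en-4-one (hydroxyl anti to the oxirane)
Conditions: HF·pyridine, pyridine, THF, 0 °C
Reagents that add atoms: none
Why: Selective desilylation: the secondary triethylsilyl ether is cleaved well before the primary tert-butyldiphenylsilyl ether, and the oxirane is now part of an acid-tolerant α,β-epoxy ketone.

Step 18
Reactants: 25 (1S,5R,6R)-5,6-epoxy-1-hydroxy-2-methyl-5-(silyloxyfarnesyl)cyclohex-2-en-4-one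
Product: 26 (1R,5R,6R)-1-acetoxy-5,6-epoxy-2-methyl-5-(silyloxyfarnesyl)cyclohex-2-en-4-one (acetoxy syn to the oxirane)
Conditions: AcOH, PPh3, diisopropyl azodicarboxylate, toluene, 0 °C → rt
Reagents that add atoms: acetic acid, CC(=O)O
Why: In the Mitsunobu reaction acetate displaces the allylic oxyphosphonium group at C1 by SN2 with inversion, which turns the anti carbinol into the syn acetate of the target; the silyl ether keeps the primary chain alcohol out of the reaction.

Step 19
Reactants: 26 (1R,5R,6R)-1-acetoxy-5,6-epoxy-2-methyl-5-(silyloxyfarnesyl)cyclohex-2-en-4-one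
Product: 27 yanuthone L
Conditions: HF·pyridine, pyridine, THF, 0 °C → rt
Reagents that add atoms: none
Why: Fluoride-mediated cleavage of the primary allylic silyl ether under buffered, non-basic conditions should leave the acetate, the epoxy enone and the C1 configuration intact.

**Compound list**

1 | (2E,6E)-farnesol | CC(C)=CCC/C(C)=C/CC/C(C)=C/CO | starting material
2 | (2E,6E)-farnesyl acetate | CC(C)=CCC/C(C)=C/CC/C(C)=C/COC(C)=O | intermediate
3 | (2E,6E,10E)-12-hydroxyfarnesyl acetate | OC/C(C)=C/CC/C(C)=C/CC/C(C)=C/COC(C)=O | intermediate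
4 | (2E,6E,10E)-12-(tert-butyldiphenylsilyloxy)farnesyl acetate | CC(C)(C)[Si](c1ccccc1)(c1ccccc1)OC/C(C)=C/CC/C(C)=C/CC/C(C)=C/COC(C)=O | intermediate
5 | (2E,6E,10E)-12-(tert-butyldiphenylsilyloxy)farnesol | CC(C)(C)[Si](c1ccccc1)(c1ccccc1)OC/C(C)=C/CC/C(C)=C/CC/C(C)=C/CO | intermediate
6 | (2E,6E,10E)-12-(tert-butyldiphenylsilyloxy)farnesyl bromide | CC(C)(C)[Si](c1ccccc1)(c1ccccc1)OC/C(C)=C/CC/C(C)=C/CC/C(C)=C/CBr | intermediate
7 | 4-bromophenol | Oc1ccc(Br)cc1 | starting material
8 | (4-bromophenoxy)-tert-butyldimethylsilane | CC(C)(C)[Si](C)(C)Oc1ccc(Br)cc1 | intermediate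
9 | 4-(tert-butyldimethylsilyloxy)phenyllithium (not isolated) | [Li]c1ccc(O[Si](C)(C)C(C)(C)C)cc1 | intermediate
10 | 4-(tert-butyldimethylsilyloxy)phenylcopper (not isolated) | [Cu]c1ccc(O[Si](C)(C)C(C)(C)C)cc1 | intermediate
11 | tert-butyldimethylsilyl 4-(silyloxyfarnesyl)phenyl ether | CC(C)(C)[Si](C)(C)Oc1ccc(C/C=C(\C)CC/C=C(\C)CC/C=C(\C)CO[Si](c2ccccc2)(c2ccccc2)C(C)(C)C)cc1 | intermediate
12 | 4-(silyloxyfarnesyl)phenol | Oc1ccc(C/C=C(\C)CC/C=C(\C)CC/C=C(\C)CO[Si](c2ccccc2)(c2ccccc2)C(C)(C)C)cc1 | intermediate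
13 | 4-hydroxy-4-(silyloxyfarnesyl)cyclohexa-2,5-dienone (achiral para-quinol) | O=C1C=CC(O)(C/C=C(\C)CC/C=C(\C)CC/C=C(\C)CO[Si](c2ccccc2)(c2ccccc2)C(C)(C)C)C=C1 | intermediate
14 | 4-(triethylsilyloxy)-4-(silyloxyfarnesyl)cyclohexa-2,5-dienone (achiral) | O=C1C=CC(O[Si](CC)(CC)CC)(C/C=C(\C)CC/C=C(\C)CC/C=C(\C)CO[Si](c2ccccc2)(c2ccccc2)C(C)(C)C)C=C1 | intermediate
15 | (1R,5S,6S)-1,6-epoxy-5-(triethylsilyloxy)-5-(silyloxyfarnesyl)cyclohex-3-en-2-one, oxirane anti to the silyloxy group | O=C1C=C[C@@](O[Si](CC)(CC)CC)(C/C=C(\C)CC/C=C(\C)CC/C=C(\C)CO[Si](c3ccccc3)(c3ccccc3)C(C)(C)C)[C@H]2O[C@@H]12 | intermediate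
16 | (1R,5S,6S)-1,6-epoxy-5-hydroxy-5-(silyloxyfarnesyl)cyclohex-3-en-2-one, oxirane anti to the hydroxyl (key-step precursor) | O=C1C=C[C@@](O)(C/C=C(\C)CC/C=C(\C)CC/C=C(\C)CO[Si](c3ccccc3)(c3ccccc3)C(C)(C)C)[C@H]2O[C@@H]12 | intermediate
17 | sodium C5 alkoxide of 16 (not isolated) | O=C1C=C[C@@]([O-])(C/C=C(\C)CC/C=C(\C)CC/C=C(\C)CO[Si](c3ccccc3)(c3ccccc3)C(C)(C)C)[C@H]2O[C@@H]12.[Na+] | intermediate
18 | sodium C1 alkoxide of 19 (not isolated) | [O-][C@H]1C(=O)C=C[C@]2(C/C=C(\C)CC/C=C(\C)CC/C=C(\C)CO[Si](c3ccccc3)(c3ccccc3)C(C)(C)C)O[C@H]12.[Na+] | intermediate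
19 | (1R,5S,6R)-5,6-epoxy-1-hydroxy-5-(silyloxyfarnesyl)cyclohex-3-en-2-one, hydroxyl anti to the oxirane (key-step product) | O[C@H]1C(=O)C=C[C@]2(C/C=C(\C)CC/C=C(\C)CC/C=C(\C)CO[Si](c3ccccc3)(c3ccccc3)C(C)(C)C)O[C@H]12 | intermediate
20 | (1R,5S,6R)-5,6-epoxy-1-(triethylsilyloxy)-5-(silyloxyfarnesyl)cyclohex-3-en-2-one | CC[Si](CC)(CC)O[C@H]1C(=O)C=C[C@]2(C/C=C(\C)CC/C=C(\C)CC/C=C(\C)CO[Si](c3ccccc3)(c3ccccc3)C(C)(C)C)O[C@H]12 | intermediate
21 | methyllithium | [Li]C | starting material
22 | methylcerium dichloride (not isolated) | C[Ce](Cl)Cl | intermediate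
23 | (1R,5S,6R)-5,6-epoxy-2-methyl-1-(triethylsilyloxy)-5-(silyloxyfarnesyl)cyclohex-3-en-2-ol, mixture of C2 epimers (C2 left undefined) | CC[Si](CC)(CC)O[C@H]1C(C)(O)C=C[C@]2(C/C=C(\C)CC/C=C(\C)CC/C=C(\C)CO[Si](c3ccccc3)(c3ccccc3)C(C)(C)C)O[C@H]12 | intermediate
24 | (1S,5R,6R)-5,6-epoxy-2-methyl-1-(triethylsilyloxy)-5-(silyloxyfarnesyl)cyclohex-2-en-4-one | CC[Si](CC)(CC)O[C@H]1C(C)=CC(=O)[C@]2(C/C=C(\C)CC/C=C(\C)CC/C=C(\C)CO[Si](c3ccccc3)(c3ccccc3)C(C)(C)C)O[C@H]12 | intermediate
25 | (1S,5R,6R)-5,6-epoxy-1-hydroxy-2-methyl-5-(silyloxyfarnesyl)cyclohex-2-en-4-one, hydroxyl anti to the oxirane | O[C@H]1C(C)=CC(=O)[C@]2(C/C=C(\C)CC/C=C(\C)CC/C=C(\C)CO[Si](c3ccccc3)(c3ccccc3)C(C)(C)C)O[C@H]12 | intermediate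
26 | (1R,5R,6R)-1-acetoxy-5,6-epoxy-2-methyl-5-(silyloxyfarnesyl)cyclohex-2-en-4-one, acetoxy syn to the oxirane | CC(=O)O[C@@H]1C(C)=CC(=O)[C@]2(C/C=C(\C)CC/C=C(\C)CC/C=C(\C)CO[Si](c3ccccc3)(c3ccccc3)C(C)(C)C)O[C@H]12 | intermediate
27 | yanuthone L, (1R,5R,6R)-1-acetoxy-5,6-epoxy-5-[(2E,6E,10E)-12-hydroxyfarnesyl]-2-methylcyclohex-2-en-4-one | CC(=O)O[C@@H]1C(C)=CC(=O)[C@]2(C/C=C(\C)CC/C=C(\C)CC/C=C(\C)CO)O[C@H]12 | target

**Step count and risks**

Total step count: 19. Longest linear sequence: 18 steps (steps 1–5 and 7–19, from farnesol).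

Steps most likely to fail:

Step 11. The ion-paired catalyst may discriminate poorly between the two enantiotopic enone arms of 14, so that the epoxide forms with low enantiomeric purity. The fallback sets out from 14 and returns at 19. Dienone 14 is epoxidized without a chiral catalyst (t-BuOOH, DBU, CH2Cl2, 0 °C), relying only on the preference of the substrate for attack anti to the silyloxy group, which should give the racemic anti epoxide F1. HF·pyridine then frees the racemic epoxy quinol F2, and NaN(SiMe3)2 in THF rearranges it as in step 13 to the racemic ketol F3. A lipase-mediated kinetic resolution (Candida antarctica lipase B, vinyl acetate, t-BuOMe), with the enzyme chosen by screening for this sense, acetylates the unwanted enantiomer to the enantiomeric ketol acetate F4 and leaves the wanted alcohol, which is 19.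

Step 16. The allylic oxirane may open under the slightly acidic oxidant, or the 1,3-shift of the chromate ester may be slow because both allylic termini carry inductively withdrawing oxygen substituents. The fallback sets out from 23 and returns at 24. The oxidation is separated from the transposition: Ph3SiOReO3 (cat.) in Et2O at −50 → 0 °C moves the hydroxyl by a [3,3] shift of the perrhenate ester towards the more substituted alkene, which should give the transposed secondary allylic alcohol F5 as a mixture of C4 epimers. Dess–Martin periodinane buffered with NaHCO3 in CH2Cl2 then oxidizes it to 24.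

Step 18. Displacement at C1, which is flanked by the oxirane and the methyl-bearing alkene, may be slow, so that the oxyphosphonium ion eliminates or ionizes and the inversion is incomplete. The fallback sets out from 25 and returns at 26, and replaces the substitution by an oxidation–reduction sequence. Dess–Martin periodinane oxidizes 25 to the epoxyquinone F6. NaBH4 in MeOH at −78 °C should then deliver hydride to the C1 carbonyl (less hindered than C4, which abuts the quaternary C5, and not deactivated by the β-methyl group) from the face opposite the oxirane, giving the syn epoxy alcohol F7. Ac2O, pyridine and DMAP (cat.) convert it into 26.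

**Further compounds**

F1 | step 11 | racemic anti epoxide, 15 together with its enantiomer | O=C1C=C[C@@](O[Si](CC)(CC)CC)(C/C=C(\C)CC/C=C(\C)CC/C=C(\C)CO[Si](c3ccccc3)(c3ccccc3)C(C)(C)C)[C@H]2O[C@@H]12.O=C1C=C[C@](O[Si](CC)(CC)CC)(C/C=C(\C)CC/C=C(\C)CC/C=C(\C)CO[Si](c3ccccc3)(c3ccccc3)C(C)(C)C)[C@@H]2O[C@H]12
F2 | step 11 | racemic epoxy quinol, 16 together with its enantiomer | O=C1C=C[C@@](O)(C/C=C(\C)CC/C=C(\C)CC/C=C(\C)CO[Si](c3ccccc3)(c3ccccc3)C(C)(C)C)[C@H]2O[C@@H]12.O=C1C=C[C@](O)(C/C=C(\C)CC/C=C(\C)CC/C=C(\C)CO[Si](c3ccccc3)(c3ccccc3)C(C)(C)C)[C@@H]2O[C@H]12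
F3 | step 11 | racemic ketol, 19 together with its enantiomer | O[C@H]1C(=O)C=C[C@]2(C/C=C(\C)CC/C=C(\C)CC/C=C(\C)CO[Si](c3ccccc3)(c3ccccc3)C(C)(C)C)O[C@H]12.O[C@@H]1C(=O)C=C[C@@]2(C/C=C(\C)CC/C=C(\C)CC/C=C(\C)CO[Si](c3ccccc3)(c3ccccc3)C(C)(C)C)O[C@@H]12
F4 | step 11 | enantiomeric ketol acetate, (1S,5R,6S)-1-acetoxy-5,6-epoxy-5-(silyloxyfarnesyl)cyclohex-3-en-2-one | CC(=O)O[C@@H]1C(=O)C=C[C@@]2(C/C=C(\C)CC/C=C(\C)CC/C=C(\C)CO[Si](c3ccccc3)(c3ccccc3)C(C)(C)C)O[C@@H]12
F5 | step 16 | transposed secondary allylic alcohol, 5,6-epoxy-2-methyl-1-(triethylsilyloxy)-5-(silyloxyfarnesyl)cyclohex-2-en-4-ol, C4 epimers (C4 left undefined) | CC[Si](CC)(CC)O[C@H]1C(C)=CC(O)[C@]2(C/C=C(\C)CC/C=C(\C)CC/C=C(\C)CO[Si](c3ccccc3)(c3ccccc3)C(C)(C)C)O[C@H]12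
F6 | step 18 | epoxyquinone, (5R,6S)-5,6-epoxy-2-methyl-5-(silyloxyfarnesyl)cyclohex-2-ene-1,4-dione | O=C1C(C)=CC(=O)[C@]2(C/C=C(\C)CC/C=C(\C)CC/C=C(\C)CO[Si](c3ccccc3)(c3ccccc3)C(C)(C)C)O[C@H]12
F7 | step 18 | syn epoxy alcohol, (1R,5R,6R)-5,6-epoxy-1-hydroxy-2-methyl-5-(silyloxyfarnesyl)cyclohex-2-en-4-one | O[C@@H]1C(C)=CC(=O)[C@]2(C/C=C(\C)CC/C=C(\C)CC/C=C(\C)CO[Si](c3ccccc3)(c3ccccc3)C(C)(C)C)O[C@H]12
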